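I went through the charges.

| setting | Wednesday's | Saturday's | Monday's | Friday's | Thursday's |
|---|---|---|---|---|---|
| starting material | 100 mM | 40.0 mM | 150 mM | 100 mM | 100 mM |
| reagent | 100 mM | 40.0 mM | 100 mM | 200 mM | 100 mM |
| time |  |  |  |  | 200 min |

| run | time / min | [product] / mM |
|---|---|---|
| Wednesday's run | 10 | 20.3 |
| Wednesday's run | 20 | 34.3 |
| Wednesday's run | 30 | 43.2 |
| Wednesday's run | 40 | 46.6 |
| Wednesday's run | 50 | 50.5 |
| Saturday's run | 10 | 4.8 |
| Saturday's run | 20 | 8.3 |
| Saturday's run | 30 | 10.3 |
| Saturday's run | 40 | 13.5 |
| Saturday's run | 50 | 12.1 |
| Monday's run | 10 | 26.4 |
| Monday's run | 20 | 45.1 |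
| Monday's run | 30 | 56.8 |
| Monday's run | 40 | 62.5 |
| Monday's run | 50 | 65.5 |
| Friday's run | 10 | 29.8 |
| Friday's run | 20 | 53.9 |
| Friday's run | 30 | 66.7 |
| Friday's run | 40 | 70.8 |
| Friday's run | 50 | 73.1 |

(standard deviation of a reading: 1 mM)

- reaction order in [starting material] at the outset, round the charge of the Wednesday's run, defined at two percent of the starting material turned into product (one fixed amount of product, the same in the runs compared)
- reaction order in [reagent] at the outset, round the charge of the Wednesday's run, defined at two percent of the starting material turned into product
- product in the Thursday's run at 200 min, as a share of the starting material charged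

- Overall: starting material + reagent -> product.
- Constant volume, constant temperature.
- "The second partner" is reagent.
- An order is taken over about fifteen percent of the charge, up and down.

For Wednesday's run I took the mean rate over the first 10 min, 2.03 mM min⁻¹, and from it 24.9 min, the fading time: the product at 50 min divided by that opening rate.

Raising the starting material to Monday's charge multiplies it by 1.50, so a first-order dependence would multiply the rate by the same factor. The mean rate, 2.64 mM min⁻¹, grew by a factor of 1.30, a secant order of 0.648.

Doubling the reagent in Friday's run should double a first-order rate. The mean rate, 2.98 mM min⁻¹, grew by a factor of 1.47, a secant order of 0.554.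

Lowering both charges in Saturday's run cut the mean rate to 0.480 mM min⁻¹, a quarter of Wednesday's, though Saturday's first reading carries a scatter of 1 mM on 4.8 mM.

| Run | Opening rate | Fading time |
|---|---|---|
| Wednesday's | 2.03 mM min⁻¹ | 24.9 min |
| Saturday's | 0.480 mM min⁻¹ | 25.2 min |
| Monday's | 2.64 mM min⁻¹ | 24.8 min |
| Friday's | 2.98 mM min⁻¹ | 24.5 min |

Friday's opening rate was 6.21 times Saturday's, yet the fading times stood close together. I therefore took the rate to fade exponentially with this time constant, the product climbing towards rate times fading time. I committed to orders of 0.648 and 0.554, and, since Thursday's charge is Wednesday's, to a Thursday product just above Wednesday's last reading, 50.5 mM.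

The forecast gave 0.6, 0.55 and 54%, on this ground: “These plateaus fit an equilibrium”. Its Thursday figure, as product, stood above Wednesday's last reading, and its order in starting material below mine.

The simulation gave 0.70, 0.70 and 50.9%.

    starting material + reagent ⇌ intermediate, settled at all times (18.40 M⁻¹)
    starting material + reagent → product (0.8400 M⁻¹ min⁻¹)
    starting material → decomposed substrate (0.05892 min⁻¹)
    starting material + reagent + product → 2 product (15.36 M⁻² min⁻¹)

Thursday's shortfall came mainly from the loss of starting material to decomposed substrate: with that step removed, Thursday's yield was 96.8% instead of 50.9%. Thursday's product at 200 min, 50.9 mM, divided by the rate of the same charge in Wednesday's run at two percent turned, 2.2 mM min⁻¹, gave 23.2 min, against my fading time of 24.9 min. For Saturday's run, the rate 0.52 mM min⁻¹ and that fading time gave an estimated climb towards 12.9 mM, which put product at a quarter of the starting material charged at 37.3 min; Saturday's run reached it at 32.4 min.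

(Readings and results were generated by integration with made-up constants, and the scatter is random.)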